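**Strategy.** The route rests on disconnecting the dihydropyran ring at C3–C4 and O1–C2. C4 is a diarylmethine on C4a, and C4a sits between the oxygen-bearing ring carbons C8a (O1) and C5 (phenol). The unit C4–C4a–C8a–O1 is therefore a latent ortho-quinone methide whose two oxygens are homotopic. A chiral phosphoric acid generates it from a racemic benzhydrol and adds N-vinylacetamide across C4 and O1, closing the ring and fixing C4 (S) in one operation. The precursor is 2-[(4,5-dimethoxynaphthalen-1-yl)(hydroxy)methyl]resorcinol, made from lithiated 4-bromo-1,8-dimethoxynaphthalene and bis-silylated 2,6-dihydroxybenzaldehyde. The aminal carbon C2 is afterwards converted, via the lactol acetate, into the trans methyl-bearing centre.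

Key step: step 5

Assumption: the phosphoric acid enantiomer is chosen to deliver the 4S adduct; the sense is to be checked on the first run, and both enantiomers of the catalyst are commercial.

Remark: (2R,4S) in the target is the 2,4-trans chroman, whereas (2R,4S) in the cycloadduct is the 2,4-cis aminal; the C2 descriptor is the same only because the substituent priorities differ.

**Step 1**
Reactants: 1 1,8-dimethoxynaphthalene
Product: 2 4-bromo-1,8-dimethoxynaphthalene
Conditions: NBS (1.0 equiv), MeCN, 0 °C → rt
Reagents that add atoms: N-bromosuccinimide, O=C1CCC(=O)N1Br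
Why: Electrophilic aromatic bromination of the electron-rich naphthalene should occur para to a methoxy group (C4), and one equivalent of NBS limits dibromination.

**Step 2**
Reactants: 3 2,6-dihydroxybenzaldehyde
Product: 4 2,6-bis[(tert-butyldimethylsilyl)oxy]benzaldehyde
Conditions: TBSCl (2.5 equiv), imidazole, DMF, rt
Reagents that add atoms: tert-butyldimethylsilyl chloride, CC(C)(C)[Si](C)(C)Cl
Why: Imidazole-mediated O-silylation masks both acidic phenols as fluoride-labile ethers, so that the aldehyde can accept an organolithium.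

**Step 3**
Reactants: 2 4-bromo-1,8-dimethoxynaphthalene; 4 2,6-bis[(tert-butyldimethylsilyl)oxy]benzaldehyde
Product: 6 rac-{2,6-bis[(tert-butyldimethylsilyl)oxy]phenyl}(4,5-dimethoxynaphthalen-1-yl)methanol, via (4,5-dimethoxynaphthalen-1-yl)lithium 5 (not isolated)
Conditions: n-BuLi, THF, −78 °C; then 4, −78 °C; sat. aq. NH4Cl at −78 °C
Reagents that add atoms: none
Why: Bromine–lithium exchange outruns ortho-lithiation at −78 °C and the aryllithium adds 1,2 to the non-enolisable aldehyde, the cold quench preventing silyl migration to the new alkoxide; the carbinol centre forms racemic and is erased in step 5.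

**Step 4**
Reactants: 6 rac-{2,6-bis[(tert-butyldimethylsilyl)oxy]phenyl}(4,5-dimethoxynaphthalen-1-yl)methanol
Product: 7 rac-2-[(4,5-dimethoxynaphthalen-1-yl)(hydroxy)methyl]benzene-1,3-diol
Conditions: TBAF (2.2 equiv), AcOH (2.2 equiv), THF, 0 °C; pH 7 buffer work-up
Reagents that add atoms: none
Why: Fluoride-induced desilylation cleaves aryl silyl ethers quickly at 0 °C, and the acetic acid buffer keeps the phenols protonated so that the labile benzhydrol is not ionised; the triol is to be filtered through base-washed silica and used at once.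

**Step 5**
Reactants: 7 rac-2-[(4,5-dimethoxynaphthalen-1-yl)(hydroxy)methyl]benzene-1,3-diol; 8 N-vinylacetamide
Product: 10 N-[(2R,4S)-4-(4,5-dimethoxynaphthalen-1-yl)-5-hydroxy-3,4-dihydro-2H-chromen-2-yl]acetamide, via ortho-quinone methide 9 (not isolated)
Conditions: TRIP [3,3'-bis(2,4,6-triisopropylphenyl)-BINOL hydrogen phosphate] (10 mol %, enantiomer giving 4S), 8 (2.5 equiv), CH2Cl2, 0 °C → rt, slow addition of 7
Reagents that add atoms: none
Why: The acid protonates the benzylic hydroxyl and water leaves to give ortho-quinone methide 9, which is stabilised by the para-methoxynaphthyl group and whose C5 and C8a oxygens are homotopic and exchange roles by proton transfer, so that no regiochemical choice between them exists. The phosphate then binds the quinone methide oxygen through P–OH and the enamide N–H through P=O, the enamide CH2 terminus attacks C4 and the oxygen closes onto the developing N-acyliminium carbon in a concerted but asynchronous inverse-electron-demand oxa-Diels–Alder reaction, the closest known reaction type being the chiral phosphoric acid-catalysed [4+2] cycloaddition of in situ ortho-quinone methides with enamides and enecarbamates. The dihydropyran ring is closed as the six-membered ring of this [4+2] cycloaddition (in the stepwise limit a 6-exo-trig attack of the phenolic oxygen on the iminium carbon). C4 (S) is controlled by the chiral pocket of the catalyst, which leaves one face of the methide carbon open, and C2 (R, cis to the naphthyl group) by the endo orientation in which the N–H stays hydrogen-bonded to the phosphate; the C2 centre is replaced later. The step needs regioselectivity, which the polarity of the partners secures (nucleophilic enamide carbon to electrophilic C4), and chemoselectivity for the enamide over arylation of 9 by a second resorcinol ring, which the higher nucleophilicity and excess of the enamide and the slow addition of 7 secure.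

**Step 6**
Reactants: 10 N-[(2R,4S)-4-(4,5-dimethoxynaphthalen-1-yl)-5-hydroxy-3,4-dihydro-2H-chromen-2-yl]acetamide
Product: 12 (4S)-4-(4,5-dimethoxynaphthalen-1-yl)-3,4-dihydro-2H-chromene-2,5-diol (lactol; both C2 epimers), via ring-opened aldehyde 11 (not isolated)
Conditions: 1 M aq. HCl, THF, 40 °C
Reagents that add atoms: water, O
Why: Acid-catalysed hydrolysis of the N-acyl N,O-acetal (ring opening to the N-acyliminium ion, addition of water, loss of acetamide from the carbinolamide) gives aldehyde 11, which recloses on either homotopic phenol to the lactol; C4 bears no leaving group and is untouched.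

**Step 7**
Reactants: 12 (4S)-4-(4,5-dimethoxynaphthalen-1-yl)-3,4-dihydro-2H-chromene-2,5-diol
Product: 13 (4S)-4-(4,5-dimethoxynaphthalen-1-yl)-3,4-dihydro-2H-chromene-2,5-diyl diacetate (both C2 epimers)
Conditions: Ac2O, pyridine, DMAP (cat.), CH2Cl2, 0 °C → rt
Reagents that add atoms: acetic anhydride, CC(=O)OC(C)=O
Why: DMAP-catalysed acylation acetylates the phenol and the hemiacetal hydroxyl of the predominant ring-closed tautomer, which installs the anomeric acetate as the leaving group for step 8.

**Step 8**
Reactants: 13 (4S)-4-(4,5-dimethoxynaphthalen-1-yl)-3,4-dihydro-2H-chromene-2,5-diyl diacetate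
Product: 16 Cladonaphchrom A [(2R,4S)-4-(4,5-dimethoxynaphthalen-1-yl)-2-methyl-3,4-dihydro-2H-chromen-5-ol], via oxocarbenium ion 14 (not isolated), via 5-O-acetyl methylchroman 15 (not isolated)
Conditions: AlMe3 (4 equiv), CH2Cl2, −78 → 0 °C; then MeOH, 2 M aq. NaOH, rt; 1 M HCl to pH 6
Reagents that add atoms: trimethylaluminium, C[Al](C)C
Why: Trimethylaluminium ionises the anomeric acetate to oxocarbenium ion 14 and the resulting aluminate transfers methyl to C2 on the face opposite the C4 naphthyl group (organoaluminium substitution of a lactol acetate, a C-glycosylation-type reaction), which should set the 2,4-trans (2R) centre, and the hydroxide work-up saponifies the aryl acetate of 15.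

**Compound list**

1 | 1,8-dimethoxynaphthalene | COc1cccc2cccc(OC)c12 | starting material
2 | 4-bromo-1,8-dimethoxynaphthalene | COc1cccc2c(Br)ccc(OC)c12 | intermediate
3 | 2,6-dihydroxybenzaldehyde | O=Cc1c(O)cccc1O | starting material
4 | 2,6-bis[(tert-butyldimethylsilyl)oxy]benzaldehyde | O=Cc1c(O[Si](C)(C)C(C)(C)C)cccc1O[Si](C)(C)C(C)(C)C | intermediate
5 | (4,5-dimethoxynaphthalen-1-yl)lithium (formed in situ) | [Li]c1ccc(OC)c2c(OC)cccc12 | intermediate
6 | rac-{2,6-bis[(tert-butyldimethylsilyl)oxy]phenyl}(4,5-dimethoxynaphthalen-1-yl)methanol | COc1cccc2c(C(O)c3c(O[Si](C)(C)C(C)(C)C)cccc3O[Si](C)(C)C(C)(C)C)ccc(OC)c12 | intermediate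
7 | rac-2-[(4,5-dimethoxynaphthalen-1-yl)(hydroxy)methyl]benzene-1,3-diol | COc1cccc2c(C(O)c3c(O)cccc3O)ccc(OC)c12 | intermediate
8 | N-vinylacetamide | C=CNC(C)=O | starting material
9 | 6-[(4,5-dimethoxynaphthalen-1-yl)methylidene]-5-hydroxycyclohexa-2,4-dien-1-one (ortho-quinone methide, formed in situ) | O=C1C=CC=C(O)C1=Cc1ccc(OC)c2c(OC)cccc12 | intermediate
10 | N-[(2R,4S)-4-(4,5-dimethoxynaphthalen-1-yl)-5-hydroxy-3,4-dihydro-2H-chromen-2-yl]acetamide (2,4-cis) | COc1cccc2c([C@@H]3C[C@H](NC(C)=O)Oc4cccc(O)c43)ccc(OC)c12 | intermediate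
11 | (3S)-3-(2,6-dihydroxyphenyl)-3-(4,5-dimethoxynaphthalen-1-yl)propanal (formed in situ) | COc1cccc2c([C@H](CC=O)c3c(O)cccc3O)ccc(OC)c12 | intermediate
12 | (4S)-4-(4,5-dimethoxynaphthalen-1-yl)-3,4-dihydro-2H-chromene-2,5-diol (both C2 epimers) | COc1cccc2c([C@@H]3CC(O)Oc4cccc(O)c43)ccc(OC)c12 | intermediate
13 | (4S)-4-(4,5-dimethoxynaphthalen-1-yl)-3,4-dihydro-2H-chromene-2,5-diyl diacetate (both C2 epimers) | COc1cccc2c([C@@H]3CC(OC(C)=O)Oc4cccc(OC(C)=O)c43)ccc(OC)c12 | intermediate
14 | (4S)-5-acetoxy-4-(4,5-dimethoxynaphthalen-1-yl)-3,4-dihydrochromenylium (O1=C2 oxocarbenium ion, formed in situ) | COc1cccc2c([C@@H]3CC=[O+]c4cccc(OC(C)=O)c43)ccc(OC)c12 | intermediate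
15 | (2R,4S)-4-(4,5-dimethoxynaphthalen-1-yl)-2-methyl-3,4-dihydro-2H-chromen-5-yl acetate (2,4-trans, formed in situ) | COc1cccc2c([C@@H]3C[C@@H](C)Oc4cccc(OC(C)=O)c43)ccc(OC)c12 | intermediate
16 | Cladonaphchrom A, (2R,4S)-4-(4,5-dimethoxynaphthalen-1-yl)-2-methyl-3,4-dihydro-2H-chromen-5-ol (2,4-trans) | COc1cccc2c([C@@H]3C[C@@H](C)Oc4cccc(O)c43)ccc(OC)c12 | target

**Step count and risks**

Total steps: 8. Longest linear sequence: 7 steps (steps 1, 3, 4, 5, 6, 7, 8; compounds 1 → 2 → 6 → 7 → 10 → 12 → 13 → 16).

Steps most likely to fail: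

1. **Step 5 (key step).** Enantiofacial control may erode because the catalyst can engage either of the two equivalent oxygens of the symmetric quinone methide, one syn and one anti to the naphthyl group. The quinone methide may also be consumed by arylation of a second resorcinol ring. The fallback desymmetrises the precursor so that only one hydroxyl can bind the catalyst. It sets out from 3 and uses aryllithium 5. Monobenzylation of 3 (BnBr 1.0 equiv, K2CO3, acetone) should give 2-(benzyloxy)-6-hydroxybenzaldehyde F1. Deprotonation with NaH and addition of 5 (THF, −78 → 0 °C) should give racemic 3-(benzyloxy)-2-[(4,5-dimethoxynaphthalen-1-yl)(hydroxy)methyl]phenol F2. The same phosphoric acid conditions with 8 should give N-[(2R,4S)-5-(benzyloxy)-4-(4,5-dimethoxynaphthalen-1-yl)-3,4-dihydro-2H-chromen-2-yl]acetamide F3. Hydrogenolysis (H2, Pd/C, EtOAc) returns to the route at 10.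

2. **Step 8.** Before methyl is transferred, oxocarbenium ion 14 may be captured intramolecularly by the electron-rich peri carbon of the naphthalene (para to its methoxy group), or it may lose a C3 proton to give the 4H-chromene. Methyl delivery may also show poor facial bias. The fallback avoids any cation at C2 and sets out from 12. Excess MeMgBr (THF, 0 °C → rt) opens the lactol and adds to the aldehyde, giving the separable carbinol epimers 2-[(1S,3S)-1-(4,5-dimethoxynaphthalen-1-yl)-3-hydroxybutyl]benzene-1,3-diol F4 and 2-[(1S,3R)-1-(4,5-dimethoxynaphthalen-1-yl)-3-hydroxybutyl]benzene-1,3-diol F5. Intramolecular Mitsunobu etherification of F4 (PPh3, DIAD, THF, 0 °C) closes the ring through either homotopic phenol with inversion at the carbinol carbon and returns to the route at 16. F5 is set aside.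

3. **Step 6.** Cleavage of the secondary acetamide aminal may be sluggish, and under the acid required the transient N-acyliminium ion may be trapped by the naphthalene peri carbon (intramolecular amidoalkylation) instead of by water. The fallback unmasks the lactol under neutral conditions and sets out from 7. The phosphoric acid cycloaddition is run with commercial benzyl N-vinylcarbamate (C=CNC(=O)OCc1ccccc1) in place of 8, which should give benzyl N-[(2R,4S)-4-(4,5-dimethoxynaphthalen-1-yl)-5-hydroxy-3,4-dihydro-2H-chromen-2-yl]carbamate F6. Hydrogenolysis (H2, Pd/C, wet THF) should release (2R,4S)-2-amino-4-(4,5-dimethoxynaphthalen-1-yl)-3,4-dihydro-2H-chromen-5-ol F7. This primary hemiaminal ether loses ammonia by hydrolysis in the wet solvent (pH 5 buffer work-up) and returns to the route at 12.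

**Further compounds**

F1 | step 5 | 2-(benzyloxy)-6-hydroxybenzaldehyde | O=Cc1c(O)cccc1OCc1ccccc1
F2 | step 5 | rac-3-(benzyloxy)-2-[(4,5-dimethoxynaphthalen-1-yl)(hydroxy)methyl]phenol | COc1cccc2c(C(O)c3c(O)cccc3OCc3ccccc3)ccc(OC)c12
F3 | step 5 | N-[(2R,4S)-5-(benzyloxy)-4-(4,5-dimethoxynaphthalen-1-yl)-3,4-dihydro-2H-chromen-2-yl]acetamide | COc1cccc2c([C@@H]3C[C@H](NC(C)=O)Oc4cccc(OCc5ccccc5)c43)ccc(OC)c12
F4 | step 8 | 2-[(1S,3S)-1-(4,5-dimethoxynaphthalen-1-yl)-3-hydroxybutyl]benzene-1,3-diol | COc1cccc2c([C@H](C[C@H](C)O)c3c(O)cccc3O)ccc(OC)c12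
F5 | step 8 | 2-[(1S,3R)-1-(4,5-dimethoxynaphthalen-1-yl)-3-hydroxybutyl]benzene-1,3-diol | COc1cccc2c([C@H](C[C@@H](C)O)c3c(O)cccc3O)ccc(OC)c12
F6 | step 6 | benzyl N-[(2R,4S)-4-(4,5-dimethoxynaphthalen-1-yl)-5-hydroxy-3,4-dihydro-2H-chromen-2-yl]carbamate | COc1cccc2c([C@@H]3C[C@H](NC(=O)OCc5ccccc5)Oc4cccc(O)c43)ccc(OC)c12
F7 | step 6 | (2R,4S)-2-amino-4-(4,5-dimethoxynaphthalen-1-yl)-3,4-dihydro-2H-chromen-5-ol | COc1cccc2c([C@@H]3C[C@H](N)Oc4cccc(O)c43)ccc(OC)c12
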